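The synthesis rests on disconnecting ring C from ring A at two bonds, O1–C8a and C4–C4a, so that ring A enters as an aryne and C2–C3–C4 as an enantiopure beta-silyloxy Weinreb amide. In one operation fluoride should release the aryne and the alkoxide; O1 adds to C8a and the C4a anion closes the pyranone on the amide carbonyl. The step exploits the ortho pair C8a/C4a of ring A and the C5 oxygen beside C4a, which polarises the aryne and fixes the regiochemistry. The precursor is a symmetrical 4-benzyl-3,5-dimethoxy-2-silylphenyl triflate; C2 is set beforehand by asymmetric transfer hydrogenation, and chelation-controlled C5 demethylation with debenzylation ends the route.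

Key step: step 8

Assumption: the descriptor in the target SMILES corresponds to the (2R) configuration (flavanone numbering O1, C2, C3, C4, C4a, C5–C8, C8a is used throughout); compounds 1, 2, 10 and 11 are taken as commercially available.

Step 1
Reactants: 1 4-hydroxy-2,6-dimethoxybenzaldehyde; 2 1-(benzyloxy)-2-bromobenzene
Product: 4 [2-(benzyloxy)phenyl](4-hydroxy-2,6-dimethoxyphenyl)methanol (racemic), via Grignard reagent 3 (not isolated)
Conditions: 2 (3 equiv), Mg, THF, reflux; then 1, THF, 0 °C to rt; then H2O
Reagents that add atoms: none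
Why: Grignard addition to the aldehyde, after the first equivalent has deprotonated the phenol, should give the diarylmethanol, whose carbinol centre forms as a racemate and is removed in step 2.

Step 2
Reactants: 4 [2-(benzyloxy)phenyl](4-hydroxy-2,6-dimethoxyphenyl)methanol
Product: 5 4-[2-(benzyloxy)benzyl]-3,5-dimethoxyphenol
Conditions: Et3SiH, CF3CO2H, CH2Cl2, 0 °C
Reagents that add atoms: none
Why: Ionic hydrogenation, in which acid ionises the doubly benzylic, donor-stabilised carbinol to a cation of para-quinone methide type that Et3SiH should reduce to the diarylmethane.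

Step 3
Reactants: 5 4-[2-(benzyloxy)benzyl]-3,5-dimethoxyphenol
Product: 6 4-[2-(benzyloxy)benzyl]-2-bromo-3,5-dimethoxyphenol
Conditions: NBS (1.0 equiv), CH2Cl2, −78 to 0 °C, dark
Reagents that add atoms: N-bromosuccinimide, O=C1CCC(=O)N1Br
Why: Electrophilic aromatic bromination ortho to the free phenol, where the para position is blocked and the two ortho positions are equivalent by symmetry, so a single monobromide should result.

Step 4
Reactants: 6 4-[2-(benzyloxy)benzyl]-2-bromo-3,5-dimethoxyphenol
Product: 9 4-[2-(benzyloxy)benzyl]-3,5-dimethoxy-2-(trimethylsilyl)phenyl trifluoromethanesulfonate, via silyl ether 7 (not isolated), via lithium phenoxide 8 (not isolated)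
Conditions: HN(SiMe3)2, THF, 70 °C, then evaporation; n-BuLi, THF, −100 to −78 °C; Tf2O, −100 °C to rt
Reagents that add atoms: hexamethyldisilazane, C[Si](C)(C)N[Si](C)(C)C; trifluoromethanesulfonic anhydride, O=S(=O)(OS(=O)(=O)C(F)(F)F)C(F)(F)F
Why: O-silylation, bromine–lithium exchange, 1,3 O-to-C silyl shift (retro-Brook rearrangement) and O-triflation of the resulting phenoxide form the standard one-pot entry to ortho-silylaryl triflates.

Step 5
Reactants: 10 methyl 4-(benzyloxy)benzoate; 11 N-methoxy-N-methylacetamide
Product: 13 3-[4-(benzyloxy)phenyl]-N-methoxy-N-methyl-3-oxopropanamide, via lithium enolate 12 (not isolated)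
Conditions: LiN(i-Pr)2 (2.2 equiv), 11 (2.2 equiv), THF, −78 °C; then 10, −78 to 0 °C; then 1 M HCl
Reagents that add atoms: none
Why: Crossed Claisen condensation of the amide enolate with a non-enolisable aryl ester, in which the second equivalent of enolate deprotonates the beta-keto amide and so should prevent further addition.

Step 6
Reactants: 13 3-[4-(benzyloxy)phenyl]-N-methoxy-N-methyl-3-oxopropanamide
Product: 14 (3R)-3-[4-(benzyloxy)phenyl]-3-hydroxy-N-methoxy-N-methylpropanamide
Conditions: RuCl[(R,R)-TsDPEN](p-cymene) (1 mol %), HCO2H/Et3N (5:2), CH2Cl2, 30 °C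
Reagents that add atoms: none
Why: Noyori asymmetric transfer hydrogenation of an aryl ketone, in which the CH/π contact between the p-cymene ligand and the aryl group selects the carbonyl face, so the (R,R)-ligand should give the (R)-carbinol as it does with simple aryl methyl ketones.

Step 7
Reactants: 14 (3R)-3-[4-(benzyloxy)phenyl]-3-hydroxy-N-methoxy-N-methylpropanamide
Product: 15 (3R)-3-[4-(benzyloxy)phenyl]-N-methoxy-N-methyl-3-[(trimethylsilyl)oxy]propanamide
Conditions: N-(trimethylsilyl)imidazole, CH2Cl2, rt
Reagents that add atoms: N-(trimethylsilyl)imidazole, C[Si](C)(C)n1ccnc1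
Why: Neutral O-silylation of a secondary alcohol that touches no bond at the stereocentre and leaves a proton-free alkoxide precursor.

Step 8
Reactants: 9 4-[2-(benzyloxy)benzyl]-3,5-dimethoxy-2-(trimethylsilyl)phenyl trifluoromethanesulfonate; 15 (3R)-3-[4-(benzyloxy)phenyl]-N-methoxy-N-methyl-3-[(trimethylsilyl)oxy]propanamide
Product: 19 (2R)-6-[2-(benzyloxy)benzyl]-2-[4-(benzyloxy)phenyl]-5,7-dimethoxychroman-4-one, via aryne 16 (not isolated), via aryl anion 17 (not isolated), via hemiaminal alkoxide 18 (not isolated)
Conditions: KF, 18-crown-6, THF, 0 °C to rt (15 in slight excess); then 0.5 M HCl, 0 °C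
Reagents that add atoms: none
Why: Proposed new method: fluoride should remove the C-silyl group of 9 to release aryne 16 and the O-silyl group of 15 to release a proton-free alkoxide, which adds to C8a, the aryne carbon remote from the flanking methoxy group, to leave aryl anion 17 at C4a; this anion should attack the tethered Weinreb carbonyl to give tetrahedral adduct 18, which cannot enolise or ring-open and collapses to the ketone only on mildly acidic work-up. The closest known reaction type is the tandem nucleophilic addition–intramolecular acyl substitution of arynes with salicylate esters that gives xanthones, supported by the acyl-alkylation of arynes with beta-keto esters; an aliphatic beta-silyloxy amide as the partner is the untested element. Ring C closes in a 6-exo-trig mode by attack of C4a on C4. No lasting stereocentre is created: C2 is carried in from 15 with none of its bonds made or broken, and the hemiaminal centre of 18 is erased on hydrolysis. The step needs O-attack at C8a and not C4a, which the inductive distortion of the aryne by the C5 methoxy group secures and the C6 benzyl group reinforces sterically, and it needs acyl capture to outrun protonation of 17, which the silyl ether (no O–H) and the aprotic medium secure. Retro-aldol loss of configuration in the free alkoxide is held back by the low temperature and its fast capture by the aryne.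

Step 9
Reactants: 19 (2R)-6-[2-(benzyloxy)benzyl]-2-[4-(benzyloxy)phenyl]-5,7-dimethoxychroman-4-one
Product: 20 (+)-methylphelligrin A, (2R)-5-hydroxy-6-(2-hydroxybenzyl)-2-(4-hydroxyphenyl)-7-methoxychroman-4-one
Conditions: BCl3, C6HMe5, CH2Cl2, −78 to 0 °C; then MeOH, H2O
Reagents that add atoms: none
Why: BCl3 should cleave both aryl benzyl ethers at low temperature with pentamethylbenzene trapping the benzyl cations, and should cleave only the C5 methyl ether through the six-membered boron chelate with the C4 carbonyl, leaving the C7 methyl ether and C2 untouched.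

Compound list
1 | 4-hydroxy-2,6-dimethoxybenzaldehyde | COc1cc(O)cc(OC)c1C=O | starting material
2 | 1-(benzyloxy)-2-bromobenzene | Brc1ccccc1OCc1ccccc1 | starting material
3 | [2-(benzyloxy)phenyl]magnesium bromide | Br[Mg]c1ccccc1OCc1ccccc1 | intermediate
4 | [2-(benzyloxy)phenyl](4-hydroxy-2,6-dimethoxyphenyl)methanol (racemic) | COc1cc(O)cc(OC)c1C(O)c1ccccc1OCc1ccccc1 | intermediate
5 | 4-[2-(benzyloxy)benzyl]-3,5-dimethoxyphenol | COc1cc(O)cc(OC)c1Cc1ccccc1OCc1ccccc1 | intermediate
6 | 4-[2-(benzyloxy)benzyl]-2-bromo-3,5-dimethoxyphenol | COc1cc(O)c(Br)c(OC)c1Cc1ccccc1OCc1ccccc1 | intermediate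
7 | {4-[2-(benzyloxy)benzyl]-2-bromo-3,5-dimethoxyphenoxy}trimethylsilane | COc1cc(O[Si](C)(C)C)c(Br)c(OC)c1Cc1ccccc1OCc1ccccc1 | intermediate
8 | lithium 4-[2-(benzyloxy)benzyl]-3,5-dimethoxy-2-(trimethylsilyl)phenoxide | COc1cc([O-])c([Si](C)(C)C)c(OC)c1Cc1ccccc1OCc1ccccc1.[Li+] | intermediate
9 | 4-[2-(benzyloxy)benzyl]-3,5-dimethoxy-2-(trimethylsilyl)phenyl trifluoromethanesulfonate | COc1cc(OS(=O)(=O)C(F)(F)F)c([Si](C)(C)C)c(OC)c1Cc1ccccc1OCc1ccccc1 | intermediate
10 | methyl 4-(benzyloxy)benzoate | COC(=O)c1ccc(OCc2ccccc2)cc1 | starting material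
11 | N-methoxy-N-methylacetamide | CC(=O)N(C)OC | starting material
12 | lithium enolate of N-methoxy-N-methylacetamide | C=C([O-])N(C)OC.[Li+] | intermediate
13 | 3-[4-(benzyloxy)phenyl]-N-methoxy-N-methyl-3-oxopropanamide | CON(C)C(=O)CC(=O)c1ccc(OCc2ccccc2)cc1 | intermediate
14 | (3R)-3-[4-(benzyloxy)phenyl]-3-hydroxy-N-methoxy-N-methylpropanamide | CON(C)C(=O)C[C@H](c1ccc(OCc2ccccc2)cc1)O | intermediate
15 | (3R)-3-[4-(benzyloxy)phenyl]-N-methoxy-N-methyl-3-[(trimethylsilyl)oxy]propanamide | CON(C)C(=O)C[C@H](c1ccc(OCc2ccccc2)cc1)O[Si](C)(C)C | intermediate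
16 | 4-[2-(benzyloxy)benzyl]-3,5-dimethoxybenzyne (aryne carbons become C8a and C4a) | COC1=CC#CC(OC)=C1Cc1ccccc1OCc1ccccc1 | intermediate
17 | potassium aryl anion at C4a of the (R)-configured aryl ether of the Weinreb amide | COc1cc(O[C@H](CC(=O)N(C)OC)c2ccc(OCc3ccccc3)cc2)[c-]c(OC)c1Cc1ccccc1OCc1ccccc1.[K+] | intermediate
18 | potassium (2R)-6-[2-(benzyloxy)benzyl]-2-[4-(benzyloxy)phenyl]-5,7-dimethoxy-4-[methoxy(methyl)amino]chroman-4-olate (both C4 epimers) | COc1cc2c(c(OC)c1Cc1ccccc1OCc1ccccc1)C([O-])(N(C)OC)C[C@H](c1ccc(OCc3ccccc3)cc1)O2.[K+] | intermediate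
19 | (2R)-6-[2-(benzyloxy)benzyl]-2-[4-(benzyloxy)phenyl]-5,7-dimethoxychroman-4-one | COc1cc2c(c(OC)c1Cc1ccccc1OCc1ccccc1)C(=O)C[C@H](c1ccc(OCc3ccccc3)cc1)O2 | intermediate
20 | (+)-methylphelligrin A, (2R)-5-hydroxy-6-(2-hydroxybenzyl)-2-(4-hydroxyphenyl)-7-methoxychroman-4-one | COc1cc2c(c(O)c1Cc1ccccc1O)C(=O)C[C@H](c1ccc(O)cc1)O2 | target

Total step count: 9 steps.
Longest linear sequence: 6 steps (steps 1, 2, 3, 4, 8, 9); the amide branch (steps 5, 6, 7) joins at step 8.

Steps most likely to fail

1. Step 8 (key step, new method). The liberated alkoxide may undergo retro-aldol cleavage or lose configuration before it is captured. The aryl anion may be protonated or may deprotonate the amide alpha-position instead of acylating. Addition of the alkoxide to the aryne may also be too slow. The fallback uses known chemistry, sets out from 5 and comes back at 19. Ortho-acetylation of phenol 5 (Ac2O, BF3·OEt2, 0 °C to rt; the two ortho positions are equivalent) should give 1-{3-[2-(benzyloxy)benzyl]-6-hydroxy-2,4-dimethoxyphenyl}ethan-1-one F1. Condensation with Me2NCH(OMe)2 in toluene at 90 °C should give the enaminone (E)-1-{3-[2-(benzyloxy)benzyl]-6-hydroxy-2,4-dimethoxyphenyl}-3-(dimethylamino)prop-2-en-1-one F2. Acid-induced cyclisation (HCl, CH2Cl2) should give the chromone 6-[2-(benzyloxy)benzyl]-5,7-dimethoxy-4H-chromen-4-one F3. Asymmetric 1,4-addition (Hayashi–Miyaura reaction) of commercial 4-(benzyloxy)phenylboronic acid, with [Rh(OH)(cod)]2 and an electron-poor chiral MeO-BIPHEP-type bisphosphine in toluene/H2O, the ligand enantiomer being chosen to deliver the (2R) product, should then give 19.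

2. Step 9. The Lewis acid may ionise the C2–O1 bond and open ring C to the chalcone, eroding enantiopurity, or benzyl cations may transfer to the electron-rich rings. The fallback sets out from 19 and comes back at 20, separating the two deprotections. Neutral hydrogenolysis (H2, Pd/C, EtOAc) should give (2R)-6-(2-hydroxybenzyl)-2-(4-hydroxyphenyl)-5,7-dimethoxychroman-4-one F4. The milder chelating MgI2·OEt2 in THF/toluene should then remove only the C5 methyl group through the magnesium chelate with the C4 carbonyl to give 20.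

3. Step 1. Conversion may be low because the para-phenoxide formed first deactivates the formyl group, and the labile para-hydroxy carbinol may dehydrate and oligomerise on work-up. The fallback sets out from 1 and comes back at 5, masking the phenol so that a neutral aldehyde is attacked. Silylation of 1 (i-Pr3SiCl, imidazole, DMF) should give 2,6-dimethoxy-4-[(triisopropylsilyl)oxy]benzaldehyde F5. Addition of Grignard reagent 3 should give [2-(benzyloxy)phenyl]{2,6-dimethoxy-4-[(triisopropylsilyl)oxy]phenyl}methanol F6. Ionic hydrogenation (Et3SiH, CF3CO2H) should give {4-[2-(benzyloxy)benzyl]-3,5-dimethoxyphenoxy}triisopropylsilane F7, and Bu4NF in THF should release 5.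

Further compounds
F1 | step 8 | 1-{3-[2-(benzyloxy)benzyl]-6-hydroxy-2,4-dimethoxyphenyl}ethan-1-one | COc1cc(O)c(C(C)=O)c(OC)c1Cc1ccccc1OCc1ccccc1
F2 | step 8 | (E)-1-{3-[2-(benzyloxy)benzyl]-6-hydroxy-2,4-dimethoxyphenyl}-3-(dimethylamino)prop-2-en-1-one | COc1cc(O)c(C(=O)/C=C/N(C)C)c(OC)c1Cc1ccccc1OCc1ccccc1
F3 | step 8 | 6-[2-(benzyloxy)benzyl]-5,7-dimethoxy-4H-chromen-4-one | COc1cc2occc(=O)c2c(OC)c1Cc1ccccc1OCc1ccccc1
F4 | step 9 | (2R)-6-(2-hydroxybenzyl)-2-(4-hydroxyphenyl)-5,7-dimethoxychroman-4-one | COc1cc2c(c(OC)c1Cc1ccccc1O)C(=O)C[C@H](c1ccc(O)cc1)O2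
F5 | step 1 | 2,6-dimethoxy-4-[(triisopropylsilyl)oxy]benzaldehyde | COc1cc(O[Si](C(C)C)(C(C)C)C(C)C)cc(OC)c1C=O
F6 | step 1 | [2-(benzyloxy)phenyl]{2,6-dimethoxy-4-[(triisopropylsilyl)oxy]phenyl}methanol (racemic) | COc1cc(O[Si](C(C)C)(C(C)C)C(C)C)cc(OC)c1C(O)c1ccccc1OCc1ccccc1
F7 | step 1 | {4-[2-(benzyloxy)benzyl]-3,5-dimethoxyphenoxy}triisopropylsilane | COc1cc(O[Si](C(C)C)(C(C)C)C(C)C)cc(OC)c1Cc1ccccc1OCc1ccccc1
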